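The target makes more of itself. Each target that meets starting material and coupling partner leaves as two, and a slow direct step supplies the first of it. Meanwhile the coupling partner condenses with itself and the protic impurity quenches starting material.

    starting material + coupling partner + target → 2 target (k1 = 0.70 /M²/s)
    starting material + coupling partner → target (k2 = 6.0 × 10⁻⁴ /M/s)
    2 coupling partner → self-condensation product (k3 = 0.0071 /M/s)
    starting material + protic impurity → quenched substrate (k4 = 0.042 /M/s)

| flask | starting material | coupling partner | protic impurity | time |
|---|---|---|---|---|
| delta | 0.40 M | 1.05 equiv | 0.0500 M | 3.0 min |
| zeta | 0.40 M | 1.05 equiv | 0.0800 M | 3.0 min |
| eta | 0.40 M | 1.05 equiv | 0.120 M | 3.0 min |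

- amount of target at the end, in percent of the starting material charged for delta, zeta, eta, in this order
- how that number moves from the first to the last of them (falls all the way / hardly changes / falls, then rises / rises, then falls / rises all the way)

- a doubled species enters its step squared and goes two at a time
- "hardly changes" means that all values lie within two and a half points (for a concentration: within two and a half percent of the largest)
- run time (delta): 3.0 min

My bench rule says that 1.05 equiv of coupling partner makes starting material the limiting reagent, so the yield is whatever the impurity leaves: for delta, 87.5 %. The rule stands while the partner's spare, 0.420 M less 0.40 M, or 0.0200 M, covers what self-condensation takes before coupling gets going.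

So I solve both ends and join them. At the early end, the autocatalytic step overtakes the direct one once c(target) passes the ratio of their constants, 8.57 × 10⁻⁴ M. From there target grows exponentially, with 0.70 /M²/s times c(starting material) times c(coupling partner) as its rate per unit of target. Run at the charged concentrations, that growth reaches c(starting material) at a take-off time of 0.871 min.

At the late end, each target costs one coupling partner, so the charged partner less what has condensed by take-off is the most target the flask can hold. Second-order loss up to then, with coupling left out, leaves c(coupling partner) at 0.320 M. That is a loss of 0.0998 M, 4.99 times the spare, so the border is crossed.

I call the surviving partner, as a share of the starting material charged, the partner ceiling: 80.1 %, which is lower than the bench rule gave. This is a lid rather than a yield at 3.0 min, and the impurity stands nowhere in it. For the shape I reckon the share of protic impurity that has quenched starting material by take-off, with c(starting material) held at its charge: 58.4 %. Between delta and eta that opens a gap of 10.2 % of the starting material charged, wider than the 2.50 % band. I take a gap of that size to reach the target, so my answer is: falls all the way.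

The forecast gives 72 %, 68 % and 62 %, so falls all the way, saying: “More impurity removes starting material and slightly delays take-off, giving the side reaction longer”. Its first figure lies under my ceiling.

The simulation gives 73.3 %, 70.7 % and 66.7 %: falls all the way. In delta, quenching reached the mid-point of its turnover at 0.505 min and self-condensation had 97 % of its turnover behind it at 1.50 min, while the autocatalytic step reached its mid-point at 1.12 min, later than my take-off. After 30.0 min, delta holds 78.0 % target with 0 % coupling partner, under the ceiling, and eta holds 74.6 % target with 0.761 % coupling partner, also under it.

The constants are made up, and the outcome is calculated.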